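**Retrosynthetic overview**

1. The strategy rests on ring B (C1'–C6'; C1' bonded to chroman C3, OMe on C2', C4' and C5', C=O at C3' and C6'). This hexasubstituted, penta-oxygenated quinone ring is assembled from a four-carbon and a two-carbon piece, not by substitution on an arene.
2. Endgame: target 23 ⇐ hydroxyquinone 22 ⇐ silyloxyquinone 21 ⇐ para-methoxyphenol 20 (C3' carbonyl unmasked by oxidative demethylation, C2' OMe from the silyl ether).
3. Key disconnection: 20 ⇐ 2,3,4-trimethoxycyclobutenone 15 (C3'–C6') + siloxyalkyne 12 (C1', C2') by vinylketene benzannulation, forming C6'–C1', C2'–C3' and C5'–C6'.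
4. 12 ⇐ ester 9 (Kowalski ynolate silylation) ⇐ acid 8 (C3 set by Ru–BINAP hydrogenation) ⇐ chromene 6 ⇐ salicylaldehyde 4 + acrylate 5; 15 ⇐ dimethyl squarate 13.
5. Ring order: ring A is bought with 1, ring C is closed in step 3, ring B is closed last in step 10.

Key step: step 10

Assumption: in step 5 the (S)-BINAP complex is taken to give the (3R)-acid by analogy with the hydrogenation of tiglic acid; the sense would be checked on the first batch and the (R)-BINAP complex used if it is the reverse.

Remark: C3 keeps one spatial arrangement throughout; its descriptor is R in 8–10 and S from 11 on only because the priority of the C3 substituent changes.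

**Route**

Step 1
Reactants: 1 2,3,4-trimethoxybenzaldehyde
Product: 3 2,3,4-trimethoxyphenol, via 2,3,4-trimethoxyphenyl formate 2 (not isolated)
Conditions: 30% H2O2, cat. H2SO4, MeOH, 25 °C
Reagents that add atoms: hydrogen peroxide, OO
Why: Acid-catalysed Dakin (Baeyer–Villiger-type) oxidation, in which the electron-rich aryl group migrates in the peroxide adduct to give formate 2, which is methanolysed in the same flask.

Step 2
Reactants: 3 2,3,4-trimethoxyphenol
Product: 4 2-hydroxy-3,4,5-trimethoxybenzaldehyde
Conditions: MgCl2, Et3N, (CH2O)n, MeCN, reflux; aq. HCl work-up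
Reagents that add atoms: paraformaldehyde (formaldehyde), C=O
Why: Casnati–Skattebøl ortho-formylation, in which the magnesium phenoxide delivers formaldehyde to the only free ortho position (C6 of 3, the para position being blocked by OMe) and hydride transfer to a second formaldehyde gives the aldehyde.

Step 3
Reactants: 4 2-hydroxy-3,4,5-trimethoxybenzaldehyde; 5 tert-butyl acrylate
Product: 6 tert-butyl 6,7,8-trimethoxy-2H-chromene-3-carboxylate
Conditions: DABCO (1 equiv), CHCl3/H2O, 25–40 °C
Reagents that add atoms: none
Why: DABCO-mediated Baylis–Hillman/oxa-Michael annulation of a salicylaldehyde with an acrylate, followed by loss of water, closes ring C, and the tert-butyl ester suppresses lactonisation to the coumarin.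

Step 4
Reactants: 6 tert-butyl 6,7,8-trimethoxy-2H-chromene-3-carboxylate
Product: 7 6,7,8-trimethoxy-2H-chromene-3-carboxylic acid
Conditions: CF3CO2H, CH2Cl2, 0 → 25 °C
Reagents that add atoms: none
Why: Acidolysis of the tert-butyl ester (E1 loss of the tert-butyl cation) frees the carboxylic acid that the hydrogenation catalyst needs as a binding group.

Step 5
Reactants: 7 6,7,8-trimethoxy-2H-chromene-3-carboxylic acid
Product: 8 (3R)-6,7,8-trimethoxychroman-3-carboxylic acid
Conditions: Ru(OAc)2[(S)-BINAP] (1 mol %), H2 (50 bar), MeOH, 30 °C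
Reagents that add atoms: none
Why: Noyori asymmetric hydrogenation of an α,β-unsaturated carboxylic acid, in which the carboxylate binds divalent ruthenium and hydrogen is delivered to one face of the C3=C4 bond, so that the BINAP ligand sets the C3 stereocentre as R.

Step 6
Reactants: 8 (3R)-6,7,8-trimethoxychroman-3-carboxylic acid
Product: 9 methyl (3R)-6,7,8-trimethoxychroman-3-carboxylate
Conditions: Me3SiCHN2, MeOH/toluene, 0 → 25 °C
Reagents that add atoms: trimethylsilyldiazomethane, C[Si](C)(C)C=[N+]=[N-]
Why: Diazomethane-type esterification under non-basic conditions, which cannot epimerise C3.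

Step 7
Reactants: 9 methyl (3R)-6,7,8-trimethoxychroman-3-carboxylate
Product: 12 triisopropyl{[(3S)-6,7,8-trimethoxychroman-3-yl]ethynyloxy}silane, via lithium dibromoenolate 10 (not isolated), via lithium ynolate 11 (not isolated)
Conditions: CH2Br2, LiTMP (lithium 2,2,6,6-tetramethylpiperidide), THF, −78 °C; LiN(SiMe3)2; n-BuLi, −78 → 25 °C; then i-Pr3SiCl, −78 → 0 °C
Reagents that add atoms: dibromomethane, BrCBr; chlorotriisopropylsilane, CC(C)[Si](Cl)(C(C)C)C(C)C
Why: Kowalski ester homologation stopped at the ynolate, in which LiCHBr2 adds to the ester, enolate 10 undergoes Br/Li exchange and a carbenoid 1,2-shift of the chromanyl group with retention at C3 to give ynolate 11, and the bulky silyl chloride traps it on oxygen, while C3–H should stay untouched because the far more acidic CHBr2 proton is removed first.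

Step 8
Reactants: 13 dimethyl squarate
Product: 14 4-hydroxy-2,3-dimethoxycyclobut-2-en-1-one (racemic)
Conditions: LiAlH(Ot-Bu)3, THF, −78 → −20 °C; aq. NH4Cl
Reagents that add atoms: none
Why: Monoreduction of a squarate ester, in which the hindered hydride adds once in 1,2-fashion to a ring carbonyl and the aluminium alkoxide formed resists further reduction; the new C4 centre is racemic and disappears on aromatisation.

Step 9
Reactants: 14 4-hydroxy-2,3-dimethoxycyclobut-2-en-1-one
Product: 15 2,3,4-trimethoxycyclobut-2-en-1-one (racemic)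
Conditions: MeI, Ag2O, 4 Å molecular sieves, Et2O, 25 °C, dark; filtration through base-washed silica
Reagents that add atoms: iodomethane, CI
Why: Purdie methylation under neutral conditions, chosen because acid would ionise the C4–O bond and lead to methyl semisquarate.

Step 10
Reactants: 15 2,3,4-trimethoxycyclobut-2-en-1-one (1.5 equiv); 12 triisopropyl{[(3S)-6,7,8-trimethoxychroman-3-yl]ethynyloxy}silane
Product: 20 4,5,6-trimethoxy-2-[(3S)-6,7,8-trimethoxychroman-3-yl]-3-(triisopropylsilyloxy)phenol, via vinylketene 16 (not isolated), via 4-vinylcyclobutenone 17 (not isolated), via dienylketene 18 (not isolated), via cyclohexadienone 19 (not isolated)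
Conditions: toluene (degassed), 80 → 110 °C, sealed base-washed tube, Ar
Reagents that add atoms: none
Why: Heating opens cyclobutenone 15 by 4π-electrocyclic cleavage of its C1–C4 bond, the C4 methoxy turning outward, to vinylketene 16, whose ketene C=C adds across the siloxyalkyne in a [2+2] cycloaddition (ketene carbonyl carbon to the chroman-bearing alkyne carbon, C6'–C1'; ketene α-carbon to the silyloxy carbon, C2'–C3') to give 4-vinylcyclobutenone 17. A second 4π opening, again with the ring methoxy outward and therefore the dimethoxyvinyl arm inward, gives dienylketene 18, which closes ring B by a thermal disrotatory 6π-electrocyclisation (C5'–C6') to cyclohexadienone 19, and enolisation delivers phenol 20. The closest known reaction is the Danheiser benzannulation of a cyclobutenone with a siloxyalkyne, applied here to a trimethoxy-substituted cyclobutenone. No stereocentre is formed, and C3 of the chroman lies outside the reacting π-system and sees only neutral thermal conditions. The step needs a single regiochemistry in the [2+2] event, and the polarisation of the siloxyalkyne (nucleophilic at the carbon remote from oxygen) secures it, so that the chroman ends up between OH and OSi(i-Pr)3.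

Step 11
Reactants: 20 4,5,6-trimethoxy-2-[(3S)-6,7,8-trimethoxychroman-3-yl]-3-(triisopropylsilyloxy)phenol
Product: 21 2,3-dimethoxy-5-[(3S)-6,7,8-trimethoxychroman-3-yl]-6-(triisopropylsilyloxy)cyclohexa-2,5-diene-1,4-dione
Conditions: PhI(OAc)2, MeCN/H2O 3:1, 0 °C
Reagents that add atoms: water, O
Why: Oxidative demethylation of a para-methoxyphenol with PhI(OAc)2, in which ligand exchange at iodine, attack of water at the para carbon (C3') and loss of methanol give the para-quinone under conditions that the silyl ether and the chroman should survive.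

Step 12
Reactants: 21 2,3-dimethoxy-5-[(3S)-6,7,8-trimethoxychroman-3-yl]-6-(triisopropylsilyloxy)cyclohexa-2,5-diene-1,4-dione
Product: 22 2-hydroxy-5,6-dimethoxy-3-[(3S)-6,7,8-trimethoxychroman-3-yl]cyclohexa-2,5-diene-1,4-dione
Conditions: Bu4NF, AcOH, THF, 0 °C
Reagents that add atoms: none
Why: Fluoride-mediated desilylation of a vinylogous silyl ester releases the acidic 2-hydroxyquinone, and the acetic acid buffer protects the quinone from base-induced decomposition.

Step 13
Reactants: 22 2-hydroxy-5,6-dimethoxy-3-[(3S)-6,7,8-trimethoxychroman-3-yl]cyclohexa-2,5-diene-1,4-dione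
Product: 23 2,3,5-trimethoxy-6-[(3S)-6,7,8-trimethoxychroman-3-yl]cyclohexa-2,5-diene-1,4-dione (target)
Conditions: Me3SiCHN2, MeOH/CH2Cl2, 0 °C
Reagents that add atoms: trimethylsilyldiazomethane, C[Si](C)(C)C=[N+]=[N-]
Why: The hydroxyquinone is a vinylogous carboxylic acid and should be O-methylated by diazomethane generated in the flask from Me3SiCHN2 and methanol (esterification-type methylation), which completes the target without touching C3.

**Compound list**

1 | 2,3,4-trimethoxybenzaldehyde | COc1ccc(C=O)c(OC)c1OC | starting material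
2 | 2,3,4-trimethoxyphenyl formate | COc1ccc(OC=O)c(OC)c1OC | intermediate (not isolated)
3 | 2,3,4-trimethoxyphenol | COc1ccc(O)c(OC)c1OC | intermediate
4 | 2-hydroxy-3,4,5-trimethoxybenzaldehyde | COc1cc(C=O)c(O)c(OC)c1OC | intermediate
5 | tert-butyl acrylate | C=CC(=O)OC(C)(C)C | starting material
6 | tert-butyl 6,7,8-trimethoxy-2H-chromene-3-carboxylate | CC(C)(C)OC(=O)C1=Cc2cc(OC)c(OC)c(OC)c2OC1 | intermediate
7 | 6,7,8-trimethoxy-2H-chromene-3-carboxylic acid | OC(=O)C1=Cc2cc(OC)c(OC)c(OC)c2OC1 | intermediate
8 | (3R)-6,7,8-trimethoxychroman-3-carboxylic acid | OC(=O)[C@H]1COc2c(cc(OC)c(OC)c2OC)C1 | intermediate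
9 | methyl (3R)-6,7,8-trimethoxychroman-3-carboxylate | COC(=O)[C@H]1COc2c(cc(OC)c(OC)c2OC)C1 | intermediate
10 | lithium 2,2-dibromo-1-[(3R)-6,7,8-trimethoxychroman-3-yl]ethenolate | [Li+].[O-]C(=C(Br)Br)[C@H]1COc2c(cc(OC)c(OC)c2OC)C1 | intermediate (not isolated)
11 | lithium 2-[(3S)-6,7,8-trimethoxychroman-3-yl]ethynolate | [Li+].[O-]C#C[C@H]1COc2c(cc(OC)c(OC)c2OC)C1 | intermediate (not isolated)
12 | triisopropyl{[(3S)-6,7,8-trimethoxychroman-3-yl]ethynyloxy}silane | CC(C)[Si](OC#C[C@H]1COc2c(cc(OC)c(OC)c2OC)C1)(C(C)C)C(C)C | intermediate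
13 | dimethyl squarate (3,4-dimethoxycyclobut-3-ene-1,2-dione) | COC1=C(OC)C(=O)C1=O | starting material
14 | 4-hydroxy-2,3-dimethoxycyclobut-2-en-1-one (racemic) | O=C1C(OC)=C(OC)C1O | intermediate
15 | 2,3,4-trimethoxycyclobut-2-en-1-one (racemic) | O=C1C(OC)=C(OC)C1OC | intermediate
16 | (3Z)-2,3,4-trimethoxybuta-1,3-dien-1-one | O=C=C(OC)/C(OC)=C/OC | intermediate (not isolated)
17 | 4-[(Z)-1,2-dimethoxyethenyl]-4-methoxy-2-[(3S)-6,7,8-trimethoxychroman-3-yl]-3-(triisopropylsilyloxy)cyclobut-2-en-1-one (both C4 epimers) | O=C1C([C@H]2COc3c(cc(OC)c(OC)c3OC)C2)=C(O[Si](C(C)C)(C(C)C)C(C)C)C1(OC)/C(OC)=C/OC | intermediate (not isolated)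
18 | (3Z,5Z)-4,5,6-trimethoxy-2-[(3S)-6,7,8-trimethoxychroman-3-yl]-3-(triisopropylsilyloxy)hexa-1,3,5-trien-1-one | O=C=C([C@H]1COc2c(cc(OC)c(OC)c2OC)C1)/C(O[Si](C(C)C)(C(C)C)C(C)C)=C(OC)\C(OC)=C\OC | intermediate (not isolated)
19 | 4,5,6-trimethoxy-2-[(3S)-6,7,8-trimethoxychroman-3-yl]-3-(triisopropylsilyloxy)cyclohexa-2,4-dien-1-one (both C6 epimers) | O=C1C([C@H]2COc3c(cc(OC)c(OC)c3OC)C2)=C(O[Si](C(C)C)(C(C)C)C(C)C)C(OC)=C(OC)C1OC | intermediate (not isolated)
20 | 4,5,6-trimethoxy-2-[(3S)-6,7,8-trimethoxychroman-3-yl]-3-(triisopropylsilyloxy)phenol | Oc1c(OC)c(OC)c(OC)c(O[Si](C(C)C)(C(C)C)C(C)C)c1[C@H]1COc2c(cc(OC)c(OC)c2OC)C1 | intermediate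
21 | 2,3-dimethoxy-5-[(3S)-6,7,8-trimethoxychroman-3-yl]-6-(triisopropylsilyloxy)cyclohexa-2,5-diene-1,4-dione | COC1=C(OC)C(=O)C([C@H]2COc3c(cc(OC)c(OC)c3OC)C2)=C(O[Si](C(C)C)(C(C)C)C(C)C)C1=O | intermediate
22 | 2-hydroxy-5,6-dimethoxy-3-[(3S)-6,7,8-trimethoxychroman-3-yl]cyclohexa-2,5-diene-1,4-dione | COC1=C(OC)C(=O)C([C@H]2COc3c(cc(OC)c(OC)c3OC)C2)=C(O)C1=O | intermediate
23 | 2,3,5-trimethoxy-6-[(3S)-6,7,8-trimethoxychroman-3-yl]cyclohexa-2,5-diene-1,4-dione | COC1=C(OC)C(=O)C([C@H]2COc3c(cc(OC)c(OC)c3OC)C2)=C(OC)C1=O | target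

**Step count**

Total: 13 steps. Longest linear sequence: 11 steps (steps 1–7, then 10–13); steps 8–9 form the second branch.

**Steps most likely to fail, with fallbacks**

Step 10 (benzannulation). The electron-rich vinylketene 16 may dimerise, or acylate the product phenol, faster than it adds to the hindered secondary-alkyl siloxyalkyne. Ring opening of 15 may also need temperatures at which 12 decomposes. The fallback is the Moore rearrangement of a 4-alkynyl-4-hydroxycyclobutenone, the established squarate route to oxygenated quinones. It sets out from methyl ester 9 and dimethyl squarate 13 and comes back to the route at hydroxyquinone 22. Ester 9 is first taken to the terminal alkyne (3S)-3-ethynyl-6,7,8-trimethoxychroman F3 by the three operations described under step 7 below. Its lithium acetylide (n-BuLi, THF, −78 °C) would add to one carbonyl of 13 to give alkynyl carbinol F4. Heating F4 in p-xylene should give, by ring opening, closure onto the alkyne and hydrogen shift, the dimethoxyquinone F5, which lacks only the C2' oxygen. Weitz–Scheffer epoxidation of the C1'=C2' bond (H2O2, Na2CO3, aq. THF) would give epoxide F6, and acid-promoted isomerisation (cat. H2SO4, AcOH) should open it to 22, which is methylated as in step 13.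

Step 7 (ynolate formation and silylation). The lithium amide may remove the C3 proton of ester 9 in competition with formation and addition of LiCHBr2, so that C3 epimerises or ring C opens by E1cB loss of the aryloxide. Silylation of ynolate 11 may also stay incomplete. The fallback makes the ynolate from a terminal alkyne instead of an ester. It sets out from methyl ester 9 and comes back at siloxyalkyne 12. Reduction with i-Bu2AlH (CH2Cl2, −78 °C) would give (3R)-6,7,8-trimethoxychroman-3-carbaldehyde F1, used crude. Corey–Fuchs homologation would follow: CBr4, PPh3, CH2Cl2, 0 °C to the dibromoalkene F2, then n-BuLi, THF, −78 °C and aq. NH4Cl to the alkyne F3. F3 would be deprotonated (n-BuLi) and oxidised in the same flask with lithium tert-butyl peroxide (t-BuOOH/LiN(SiMe3)2, THF, −78 → 0 °C) to the same ynolate 11, which i-Pr3SiOTf silylates to 12.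

Step 5 (asymmetric hydrogenation). Facial discrimination on the cyclic trisubstituted acid may be insufficient, or the allylic C2–O bond may be hydrogenolysed. The fallback is classical resolution. It sets out from chromene acid 7 and comes back at acid 8. Hydrogenation over Pd/C (H2, EtOAc, 25 °C) would give the racemic acid F7. Crystallisation with a single enantiomer of 1-phenylethylamine from EtOH should deposit one diastereomeric salt, the one wanted being the salt of the (3R)-acid F8; which antipode of the amine pairs with the (3R)-acid has to be found by trial. Acidification (aq. HCl) would return 8.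

**Further compounds**

F1 | step 7 | (3R)-6,7,8-trimethoxychroman-3-carbaldehyde | O=C[C@H]1COc2c(cc(OC)c(OC)c2OC)C1
F2 | step 7 | (3S)-3-(2,2-dibromoethenyl)-6,7,8-trimethoxychroman | BrC(Br)=C[C@H]1COc2c(cc(OC)c(OC)c2OC)C1
F3 | step 7 | (3S)-3-ethynyl-6,7,8-trimethoxychroman | C#C[C@H]1COc2c(cc(OC)c(OC)c2OC)C1
F4 | step 10 | 4-hydroxy-2,3-dimethoxy-4-{[(3S)-6,7,8-trimethoxychroman-3-yl]ethynyl}cyclobut-2-en-1-one (both carbinol epimers) | COC1=C(OC)C(O)(C#C[C@H]2COc3c(cc(OC)c(OC)c3OC)C2)C1=O
F5 | step 10 | 2,3-dimethoxy-5-[(3S)-6,7,8-trimethoxychroman-3-yl]cyclohexa-2,5-diene-1,4-dione | COC1=C(OC)C(=O)C([C@H]2COc3c(cc(OC)c(OC)c3OC)C2)=CC1=O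
F6 | step 10 | 3,4-dimethoxy-1-[(3R)-6,7,8-trimethoxychroman-3-yl]-7-oxabicyclo[4.1.0]hept-3-ene-2,5-dione (epoxide of F5, both epoxide diastereomers) | COC1=C(OC)C(=O)C2(OC2C1=O)[C@H]1COc2c(cc(OC)c(OC)c2OC)C1
F7 | step 5 | rac-6,7,8-trimethoxychroman-3-carboxylic acid | OC(=O)C1COc2c(cc(OC)c(OC)c2OC)C1
F8 | step 5 | 1-phenylethylammonium (3R)-6,7,8-trimethoxychroman-3-carboxylate (one diastereomer; the SMILES omits the configuration of the amine) | CC([NH3+])c1ccccc1.[O-]C(=O)[C@H]1COc2c(cc(OC)c(OC)c2OC)C1
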